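## Retrosynthetic overview

1. Target ⇐ desilylation ⇐ Z-selective ring-closing metathesis at C1=C10; the ten-membered carbocycle is formed last, on a preformed α-methylene-γ-lactone.
2. Lactone (first ring) ⇐ chelate-controlled addition of an (E)-alkenyl Grignard to an α-hydroxy aldehyde (C5–C6), then lactonisation (C6–O).
3. C7–OH / C8–O-senecioate ⇐ key C–O disconnection: one-flask Sharpless epoxidation and Ti-templated opening of the epoxide at C8 by senecioic acid (inversion at C8, C7–OH unveiled).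
4. Dienyl allylic alcohol ⇐ Stille coupling with methyl 2-bromoacrylate ⇐ hydroxyl-directed trans-hydrostannation of a propargylic alcohol.
5. Propargylic alcohol ⇐ asymmetric alkynylation of methacrolein with a propargyl silyl ether (sets C9).

Assumption 1: locants C1–C15 in the explanations follow germacrane numbering of the target (C6 lactone carbinol, C7 tertiary carbinol, C8 ester carbinol, C9 free carbinol, C11=C13 exocyclic methylene, C12 lactone carbonyl).
Assumption 2: (S,S)-ProPhenol is taken as the ligand enantiomer that delivers the alkyne to the Si face of methacrolein to give (R)-3; if the measured sense is opposite, (R,R)-ProPhenol is used.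

## Route

Step 1
Reactants: 1 methacrolein; 2 trimethyl(prop-2-yn-1-yloxy)silane
Product: 3 (3R)-2-methyl-6-[(trimethylsilyl)oxy]hex-1-en-4-yn-3-ol
Conditions: Me2Zn (3 equiv), (S,S)-ProPhenol (10 mol %), Ph3P=O (20 mol %), toluene, 0 °C; aq. NH4Cl
Reagents that add atoms: none
Why: Zn–ProPhenol-catalysed asymmetric alkynylation (alkynylzinc addition) works well on α-branched enals, and the dinuclear zinc pocket delivers the alkynyl group to one aldehyde face, setting C9 as (R).

Step 2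
Reactants: 3 (3R)-2-methyl-6-[(trimethylsilyl)oxy]hex-1-en-4-yn-3-ol
Product: 5 (4R)-4-[(tert-butyldimethylsilyl)oxy]-5-methylhex-5-en-2-yn-1-ol, via bis-silyl ether 4 (not isolated)
Conditions: TBSCl, imidazole, DMF, rt; then K2CO3 (cat.), MeOH, 0 °C
Reagents that add atoms: tert-butyldimethylsilyl chloride CC(C)(C)[Si](C)(C)Cl
Why: Standard silylation of the secondary alcohol followed by selective methanolysis of the far more labile primary TMS ether leaves only the C6 hydroxyl free, which is needed to direct steps 3 and 5.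

Step 3
Reactants: 5 (4R)-4-[(tert-butyldimethylsilyl)oxy]-5-methylhex-5-en-2-yn-1-ol
Product: 6 (2Z,4S)-4-[(tert-butyldimethylsilyl)oxy]-5-methyl-2-(tributylstannyl)hexa-2,5-dien-1-ol
Conditions: [Cp*RuCl]4 (2.5 mol %), Bu3SnH (1.1 equiv), CH2Cl2, rt
Reagents that add atoms: tributyltin hydride CCCC[SnH](CCCC)CCCC
Why: Ruthenium-catalysed hydroxyl-directed trans-hydrostannation puts tin on the alkyne carbon next to the free OH (C7) and hydrogen trans to it, fixing the olefin geometry (C6 trans to C9) that later becomes the 7,8-anti relationship.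

Step 4
Reactants: 6 (2Z,4S)-4-[(tert-butyldimethylsilyl)oxy]-5-methyl-2-(tributylstannyl)hexa-2,5-dien-1-ol; 7 methyl 2-bromoprop-2-enoate
Product: 8 methyl (3E,5S)-5-[(tert-butyldimethylsilyl)oxy]-3-(hydroxymethyl)-6-methyl-2-methylidenehepta-3,6-dienoate
Conditions: Pd(PPh3)4 (10 mol %), CuTC (1.5 equiv), DMF, 0 °C → rt
Reagents that add atoms: none
Why: Copper-assisted Stille coupling of a hindered α-stannyl allylic alcohol with a 2-haloacrylate proceeds with retention of olefin geometry and tolerates the free hydroxyl, installing the whole C11–C13 acrylate unit; the substituent cis to the acrylate blocks the s-cis conformer, so the diene does not dimerise.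

Step 5
Reactants: 8 methyl (3E,5S)-5-[(tert-butyldimethylsilyl)oxy]-3-(hydroxymethyl)-6-methyl-2-methylidenehepta-3,6-dienoate; 9 3-methylbut-2-enoic acid (senecioic acid)
Product: 11 methyl (3R,4S,5R)-5-[(tert-butyldimethylsilyl)oxy]-3-hydroxy-3-(hydroxymethyl)-6-methyl-2-methylidene-4-[(3-methylbut-2-enoyl)oxy]hept-6-enoate, via epoxy alcohol 10 (not isolated)
Conditions: Ti(OiPr)4 (1.0 equiv), D-(−)-diethyl tartrate (1.2 equiv), t-BuOOH (2 equiv), 4 Å MS, CH2Cl2, −20 °C; then Ti(OiPr)4 (1.5 equiv), 9 (2 equiv), −20 → 20 °C; aq. tartaric acid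
Reagents that add atoms: tert-butyl hydroperoxide CC(C)(C)OO
Why: Proposed new method: a one-flask Katsuki–Sharpless epoxidation and Ti(IV)-templated acyloxylative opening (net enantioselective anti-hydroxy-acyloxylation of a cross-conjugated dienol), in which Ti/D-(−)-DET epoxidises only the C7=C8 olefin (the sole olefin allylic to a free OH) under reagent control to the (2R,3R)-epoxide 10, whose alkoxide stays on titanium, and the added Ti(OiPr)4/senecioic acid forms a titanium carboxylate that activates the epoxide inside the O6–Ti–O(epoxide) chelate and delivers the carboxylate to C8 with inversion, because C7 is quaternary and its ionisation or SN2′ opening is disfavoured by the electron-poor acrylate substituent, so C7 (retention, tertiary OH) and C8 (inversion, ester) are both set; the closest known reactions are the Sharpless asymmetric epoxidation with in situ Ti(OiPr)4-mediated C3-selective opening of 2,3-epoxy alcohols by carboxylic acids, which has not been shown on a 2-(1-alkoxycarbonylvinyl) trisubstituted epoxy alcohol or with an α,β-unsaturated acid.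

Step 6
Reactants: 11 methyl (3R,4S,5R)-5-[(tert-butyldimethylsilyl)oxy]-3-hydroxy-3-(hydroxymethyl)-6-methyl-2-methylidene-4-[(3-methylbut-2-enoyl)oxy]hept-6-enoate
Product: 12 methyl (3S,4S,5R)-5-[(tert-butyldimethylsilyl)oxy]-3-formyl-3-hydroxy-6-methyl-2-methylidene-4-[(3-methylbut-2-enoyl)oxy]hept-6-enoate
Conditions: TEMPO (20 mol %), PhI(OAc)2 (1.3 equiv), CH2Cl2, rt (run directly on crude 11)
Reagents that add atoms: none
Why: TEMPO/PhI(OAc)2 oxidation converts only the primary alcohol of the primary/tertiary diol into the non-enolisable α-hydroxy aldehyde and leaves esters, olefins and the silyl ether untouched.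

Step 7
Reactants: 13 hex-5-en-1-yne
Product: 15 (1E)-1-iodo-2-methylhexa-1,5-diene, via alkenylalane 14 (not isolated)
Conditions: Me3Al (2 equiv), Cp2ZrCl2 (20 mol %), CH2Cl2, 0 °C → rt; then I2, THF, −30 °C
Reagents that add atoms: trimethylaluminium C[Al](C)C; iodine II
Why: Zirconium-catalysed Negishi carboalumination adds Me–Al syn and regioselectively across the terminal alkyne (the isolated alkene is inert), and iodinolysis with retention gives the pure (E)-iodide.

Step 8
Reactants: 12 methyl (3S,4S,5R)-5-[(tert-butyldimethylsilyl)oxy]-3-formyl-3-hydroxy-6-methyl-2-methylidene-4-[(3-methylbut-2-enoyl)oxy]hept-6-enoate; 15 (1E)-1-iodo-2-methylhexa-1,5-diene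
Product: 19 (1S,2R)-2-[(tert-butyldimethylsilyl)oxy]-1-[(2S,3R)-3-hydroxy-2-[(1E)-2-methylhexa-1,5-dien-1-yl]-4-methylidene-5-oxooxolan-3-yl]-3-methylbut-3-en-1-yl 3-methylbut-2-enoate, via alkenyllithium 16 (not isolated), via alkenylmagnesium bromide 17 (not isolated), via hydroxy ester 18 (not isolated)
Conditions: 15 (2.4 equiv), t-BuLi (4.8 equiv), Et2O, −78 °C; MgBr2·OEt2 (2.5 equiv); 12, THF, −78 °C; AcOH, −78 °C; then PPTS (cat.), CH2Cl2, rt
Reagents that add atoms: none
Why: Iodine–lithium exchange and transmetalation to magnesium retain the olefin geometry, and the Cram-chelate addition then sets C6 as (S), because the magnesium alkoxide of the tertiary hydroxyl chelates the aldehyde oxygen and the alkenyl group attacks anti to the bulky C8 branch (over the flat acrylate); the γ-hydroxy ester 18 then lactonises under mild acid to the γ-lactone with C5 and C8 cis.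

Step 9
Reactants: 19 (1S,2R)-2-[(tert-butyldimethylsilyl)oxy]-1-[(2S,3R)-3-hydroxy-2-[(1E)-2-methylhexa-1,5-dien-1-yl]-4-methylidene-5-oxooxolan-3-yl]-3-methylbut-3-en-1-yl 3-methylbut-2-enoate
Product: 20 (3aR,4S,5R,6Z,10E,11aS)-5-[(tert-butyldimethylsilyl)oxy]-3a-hydroxy-6,10-dimethyl-3-methylidene-2-oxo-2,3,3a,4,5,8,9,11a-octahydrocyclodeca[b]furan-4-yl 3-methylbut-2-enoate
Conditions: Grubbs II (20 mol %, in portions), 1,4-benzoquinone (20 mol %), toluene (0.5 mM), 80 °C
Reagents that add atoms: none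
Why: Ring-closing metathesis between the monosubstituted and the 1,1-disubstituted olefin at high dilution closes the ten-membered ring to the ring-cis (Z) trisubstituted olefin, the less strained geometry next to the existing E-C4=C5 bond, while the acrylate, senecioate and trisubstituted olefins are unreactive olefin types.

Step 10
Reactants: 20 (3aR,4S,5R,6Z,10E,11aS)-5-[(tert-butyldimethylsilyl)oxy]-3a-hydroxy-6,10-dimethyl-3-methylidene-2-oxo-2,3,3a,4,5,8,9,11a-octahydrocyclodeca[b]furan-4-yl 3-methylbut-2-enoate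
Product: 21 (3aR,4S,5R,6Z,10E,11aS)-3a,5-dihydroxy-6,10-dimethyl-3-methylidene-2-oxo-2,3,3a,4,5,8,9,11a-octahydrocyclodeca[b]furan-4-yl 3-methylbut-2-enoate
Conditions: HF·pyridine, pyridine, THF, 0 °C → rt
Reagents that add atoms: none
Why: Buffered HF·pyridine desilylation cleaves the secondary TBS ether without touching the esters, the α-methylene lactone or the tertiary allylic alcohol, and it is not basic enough to cause acyl migration.

## Compound list

1 | methacrolein (2-methylprop-2-enal) | C=C(C)C=O | starting material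
2 | trimethyl(prop-2-yn-1-yloxy)silane | C#CCO[Si](C)(C)C | starting material
3 | (3R)-2-methyl-6-[(trimethylsilyl)oxy]hex-1-en-4-yn-3-ol | C=C(C)[C@@H](O)C#CCO[Si](C)(C)C | intermediate
4 | (3R)-3-[(tert-butyldimethylsilyl)oxy]-2-methyl-6-[(trimethylsilyl)oxy]hex-1-en-4-yne (bis-silyl ether) | C=C(C)[C@@H](O[Si](C)(C)C(C)(C)C)C#CCO[Si](C)(C)C | intermediate
5 | (4R)-4-[(tert-butyldimethylsilyl)oxy]-5-methylhex-5-en-2-yn-1-ol | C=C(C)[C@@H](O[Si](C)(C)C(C)(C)C)C#CCO | intermediate
6 | (2Z,4S)-4-[(tert-butyldimethylsilyl)oxy]-5-methyl-2-(tributylstannyl)hexa-2,5-dien-1-ol | OC/C(=C/[C@H](O[Si](C)(C)C(C)(C)C)C(C)=C)[Sn](CCCC)(CCCC)CCCC | intermediate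
7 | methyl 2-bromoprop-2-enoate | C=C(Br)C(=O)OC | starting material
8 | methyl (3E,5S)-5-[(tert-butyldimethylsilyl)oxy]-3-(hydroxymethyl)-6-methyl-2-methylidenehepta-3,6-dienoate | OC/C(=C/[C@H](O[Si](C)(C)C(C)(C)C)C(C)=C)C(=C)C(=O)OC | intermediate
9 | 3-methylbut-2-enoic acid (senecioic acid) | CC(C)=CC(=O)O | starting material
10 | methyl 2-[(2R,3R)-3-[(1R)-1-[(tert-butyldimethylsilyl)oxy]-2-methylprop-2-en-1-yl]-2-(hydroxymethyl)oxiran-2-yl]prop-2-enoate (epoxy alcohol) | OC[C@@]1(C(=C)C(=O)OC)O[C@@H]1[C@H](O[Si](C)(C)C(C)(C)C)C(C)=C | intermediate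
11 | methyl (3R,4S,5R)-5-[(tert-butyldimethylsilyl)oxy]-3-hydroxy-3-(hydroxymethyl)-6-methyl-2-methylidene-4-[(3-methylbut-2-enoyl)oxy]hept-6-enoate | OC[C@](O)(C(=C)C(=O)OC)[C@@H](OC(=O)C=C(C)C)[C@H](O[Si](C)(C)C(C)(C)C)C(C)=C | intermediate
12 | methyl (3S,4S,5R)-5-[(tert-butyldimethylsilyl)oxy]-3-formyl-3-hydroxy-6-methyl-2-methylidene-4-[(3-methylbut-2-enoyl)oxy]hept-6-enoate | O=C[C@](O)(C(=C)C(=O)OC)[C@@H](OC(=O)C=C(C)C)[C@H](O[Si](C)(C)C(C)(C)C)C(C)=C | intermediate
13 | hex-5-en-1-yne | C#CCCC=C | starting material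
14 | dimethyl[(1E)-2-methylhexa-1,5-dien-1-yl]alumane (alkenylalane) | C[Al](C)/C=C(\C)CCC=C | intermediate
15 | (1E)-1-iodo-2-methylhexa-1,5-diene | I/C=C(\C)CCC=C | intermediate
16 | [(1E)-2-methylhexa-1,5-dien-1-yl]lithium | [Li]/C=C(\C)CCC=C | intermediate
17 | bromo[(1E)-2-methylhexa-1,5-dien-1-yl]magnesium | Br[Mg]/C=C(\C)CCC=C | intermediate
18 | methyl (3R,4S,5E)-3-[(1S,2R)-2-[(tert-butyldimethylsilyl)oxy]-3-methyl-1-[(3-methylbut-2-enoyl)oxy]but-3-en-1-yl]-3,4-dihydroxy-6-methyl-2-methylidenedeca-5,9-dienoate (hydroxy ester) | O[C@@H](/C=C(\C)CCC=C)[C@](O)(C(=C)C(=O)OC)[C@@H](OC(=O)C=C(C)C)[C@H](O[Si](C)(C)C(C)(C)C)C(C)=C | intermediate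
19 | (1S,2R)-2-[(tert-butyldimethylsilyl)oxy]-1-[(2S,3R)-3-hydroxy-2-[(1E)-2-methylhexa-1,5-dien-1-yl]-4-methylidene-5-oxooxolan-3-yl]-3-methylbut-3-en-1-yl 3-methylbut-2-enoate | C=C1C(=O)O[C@@H](/C=C(\C)CCC=C)[C@@]1(O)[C@@H](OC(=O)C=C(C)C)[C@H](O[Si](C)(C)C(C)(C)C)C(C)=C | intermediate
20 | (3aR,4S,5R,6Z,10E,11aS)-5-[(tert-butyldimethylsilyl)oxy]-3a-hydroxy-6,10-dimethyl-3-methylidene-2-oxo-2,3,3a,4,5,8,9,11a-octahydrocyclodeca[b]furan-4-yl 3-methylbut-2-enoate | C=C1C(=O)O[C@H]2/C=C(\C)CC/C=C(/C)[C@@H](O[Si](C)(C)C(C)(C)C)[C@H](OC(=O)C=C(C)C)[C@@]12O | intermediate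
21 | (3aR,4S,5R,6Z,10E,11aS)-3a,5-dihydroxy-6,10-dimethyl-3-methylidene-2-oxo-2,3,3a,4,5,8,9,11a-octahydrocyclodeca[b]furan-4-yl 3-methylbut-2-enoate (CNP0255427.1) | C=C1C(=O)O[C@H]2/C=C(\C)CC/C=C(/C)[C@@H](O)[C@H](OC(=O)C=C(C)C)[C@@]12O | target

## Step count and risks

Total steps: 10. Longest linear sequence: 9 (steps 1–6, 8, 9, 10); step 7 is a one-step side branch.

The three steps most likely to fail:

**Step 5 (the proposed new step).** The Lewis-acidic titanium could open the tertiary, acrylate-substituted epoxide carbon C7 or trigger SN2′ attack at C13 instead of delivering the acid to the hindered C8. The product's primary hydroxyl may also lactonise onto the methyl ester or accept the acyl group by migration before the oxidation.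
Fallback (known chemistry, the C8–O acyl bond is made by ordinary esterification): it sets out from 8 and rejoins at 19. Epoxy alcohol 10 is isolated after a standard Katsuki–Sharpless epoxidation. It is opened at C8 by Ti(OiPr)4-mediated (or W(OEt)6-catalysed) alcoholysis with p-methoxybenzyl alcohol to give methyl (3R,4S,5R)-5-[(tert-butyldimethylsilyl)oxy]-3-hydroxy-3-(hydroxymethyl)-4-[(4-methoxyphenyl)methoxy]-6-methyl-2-methylidenehept-6-enoate F1. TEMPO/PhI(OAc)2 gives methyl (3S,4S,5R)-5-[(tert-butyldimethylsilyl)oxy]-3-formyl-3-hydroxy-4-[(4-methoxyphenyl)methoxy]-6-methyl-2-methylidenehept-6-enoate F2. Chelate-controlled addition of 17 gives methyl (3R,4S,5E)-3-[(1S,2R)-2-[(tert-butyldimethylsilyl)oxy]-1-[(4-methoxyphenyl)methoxy]-3-methylbut-3-en-1-yl]-3,4-dihydroxy-6-methyl-2-methylidenedeca-5,9-dienoate F3, which lactonises with PPTS to (4R,5S)-4-[(1S,2R)-2-[(tert-butyldimethylsilyl)oxy]-1-[(4-methoxyphenyl)methoxy]-3-methylbut-3-en-1-yl]-4-hydroxy-5-[(1E)-2-methylhexa-1,5-dien-1-yl]-3-methylideneoxolan-2-one F4. DDQ in wet CH2Cl2 removes the PMB group to give (4S,5S)-4-[(1S,2R)-2-[(tert-butyldimethylsilyl)oxy]-1-hydroxy-3-methylbut-3-en-1-yl]-4-hydroxy-5-[(1E)-2-methylhexa-1,5-dien-1-yl]-3-methylideneoxolan-2-one F5. Its only free secondary hydroxyl is esterified with 9 under Yamaguchi conditions to give 19.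

**Step 8.** The facial selectivity rests on C8 being the larger group in the magnesium chelate. Co-chelation of the acrylate ester could reverse it. Conjugate addition to the acrylate or acyl migration to the tertiary alkoxide are further risks.
Fallback (non-chelating addition with the opposite facial sense): it sets out from 12 and rejoins at 19. TMSOTf/2,6-lutidine gives methyl (3S,4S,5R)-5-[(tert-butyldimethylsilyl)oxy]-3-formyl-6-methyl-2-methylidene-4-[(3-methylbut-2-enoyl)oxy]-3-[(trimethylsilyl)oxy]hept-6-enoate F6. Nozaki–Hiyama–Kishi coupling with iodide 15 (CrCl2, cat. NiCl2, DMSO) proceeds under Felkin–Anh control, which is complementary to the chelate mode, and gives methyl (3R,4S,5E)-3-[(1S,2R)-2-[(tert-butyldimethylsilyl)oxy]-3-methyl-1-[(3-methylbut-2-enoyl)oxy]but-3-en-1-yl]-4-hydroxy-6-methyl-2-methylidene-3-[(trimethylsilyl)oxy]deca-5,9-dienoate F7. PPTS/MeOH removes the TMS ether to give 18, which lactonises to 19.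

**Step 9.** Closing a strained (1(10)Z,4E)-cyclodecadiene onto a rigid lactone at a hindered isopropenyl group may give oligomers, the E-olefin or no reaction.
Fallback (macrocyclise before the lactone is formed): it sets out from 12 (with 17) and rejoins at 20. The magnesium dialkoxide of 18 is trapped in situ (TMSOTf, 2,6-lutidine, −78 °C) as methyl (3S,4S,5E)-3-[(1S,2R)-2-[(tert-butyldimethylsilyl)oxy]-3-methyl-1-[(3-methylbut-2-enoyl)oxy]but-3-en-1-yl]-6-methyl-2-methylidene-3,4-bis[(trimethylsilyl)oxy]deca-5,9-dienoate F8. RCM of this flexible open-chain ester (Grubbs II, high dilution) gives methyl 2-[(1S,2S,3E,7Z,9R,10S)-9-[(tert-butyldimethylsilyl)oxy]-4,8-dimethyl-10-[(3-methylbut-2-enoyl)oxy]-1,2-bis[(trimethylsilyl)oxy]cyclodeca-3,7-dien-1-yl]prop-2-enoate F9. PPTS/MeOH then removes both TMS ethers and the C6 hydroxyl closes the lactone across the ring to give 20.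

Further compounds
F1 | step 5 | methyl (3R,4S,5R)-5-[(tert-butyldimethylsilyl)oxy]-3-hydroxy-3-(hydroxymethyl)-4-[(4-methoxyphenyl)methoxy]-6-methyl-2-methylidenehept-6-enoate | OC[C@](O)(C(=C)C(=O)OC)[C@@H](OCc1ccc(OC)cc1)[C@H](O[Si](C)(C)C(C)(C)C)C(C)=C
F2 | step 5 | methyl (3S,4S,5R)-5-[(tert-butyldimethylsilyl)oxy]-3-formyl-3-hydroxy-4-[(4-methoxyphenyl)methoxy]-6-methyl-2-methylidenehept-6-enoate | O=C[C@](O)(C(=C)C(=O)OC)[C@@H](OCc1ccc(OC)cc1)[C@H](O[Si](C)(C)C(C)(C)C)C(C)=C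
F3 | step 5 | methyl (3R,4S,5E)-3-[(1S,2R)-2-[(tert-butyldimethylsilyl)oxy]-1-[(4-methoxyphenyl)methoxy]-3-methylbut-3-en-1-yl]-3,4-dihydroxy-6-methyl-2-methylidenedeca-5,9-dienoate | O[C@@H](/C=C(\C)CCC=C)[C@](O)(C(=C)C(=O)OC)[C@@H](OCc1ccc(OC)cc1)[C@H](O[Si](C)(C)C(C)(C)C)C(C)=C
F4 | step 5 | (4R,5S)-4-[(1S,2R)-2-[(tert-butyldimethylsilyl)oxy]-1-[(4-methoxyphenyl)methoxy]-3-methylbut-3-en-1-yl]-4-hydroxy-5-[(1E)-2-methylhexa-1,5-dien-1-yl]-3-methylideneoxolan-2-one | C=C1C(=O)O[C@@H](/C=C(\C)CCC=C)[C@@]1(O)[C@@H](OCc2ccc(OC)cc2)[C@H](O[Si](C)(C)C(C)(C)C)C(C)=C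
F5 | step 5 | (4S,5S)-4-[(1S,2R)-2-[(tert-butyldimethylsilyl)oxy]-1-hydroxy-3-methylbut-3-en-1-yl]-4-hydroxy-5-[(1E)-2-methylhexa-1,5-dien-1-yl]-3-methylideneoxolan-2-one | C=C1C(=O)O[C@@H](/C=C(\C)CCC=C)[C@@]1(O)[C@@H](O)[C@H](O[Si](C)(C)C(C)(C)C)C(C)=C
F6 | step 8 | methyl (3S,4S,5R)-5-[(tert-butyldimethylsilyl)oxy]-3-formyl-6-methyl-2-methylidene-4-[(3-methylbut-2-enoyl)oxy]-3-[(trimethylsilyl)oxy]hept-6-enoate | O=C[C@](O[Si](C)(C)C)(C(=C)C(=O)OC)[C@@H](OC(=O)C=C(C)C)[C@H](O[Si](C)(C)C(C)(C)C)C(C)=C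
F7 | step 8 | methyl (3R,4S,5E)-3-[(1S,2R)-2-[(tert-butyldimethylsilyl)oxy]-3-methyl-1-[(3-methylbut-2-enoyl)oxy]but-3-en-1-yl]-4-hydroxy-6-methyl-2-methylidene-3-[(trimethylsilyl)oxy]deca-5,9-dienoate | O[C@@H](/C=C(\C)CCC=C)[C@](O[Si](C)(C)C)(C(=C)C(=O)OC)[C@@H](OC(=O)C=C(C)C)[C@H](O[Si](C)(C)C(C)(C)C)C(C)=C
F8 | step 9 | methyl (3S,4S,5E)-3-[(1S,2R)-2-[(tert-butyldimethylsilyl)oxy]-3-methyl-1-[(3-methylbut-2-enoyl)oxy]but-3-en-1-yl]-6-methyl-2-methylidene-3,4-bis[(trimethylsilyl)oxy]deca-5,9-dienoate | C[Si](C)(C)O[C@@H](/C=C(\C)CCC=C)[C@](O[Si](C)(C)C)(C(=C)C(=O)OC)[C@@H](OC(=O)C=C(C)C)[C@H](O[Si](C)(C)C(C)(C)C)C(C)=C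
F9 | step 9 | methyl 2-[(1S,2S,3E,7Z,9R,10S)-9-[(tert-butyldimethylsilyl)oxy]-4,8-dimethyl-10-[(3-methylbut-2-enoyl)oxy]-1,2-bis[(trimethylsilyl)oxy]cyclodeca-3,7-dien-1-yl]prop-2-enoate | C=C(C(=O)OC)[C@@]1(O[Si](C)(C)C)[C@@H](O[Si](C)(C)C)/C=C(\C)CC/C=C(/C)[C@@H](O[Si](C)(C)C(C)(C)C)[C@@H]1OC(=O)C=C(C)C
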